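The trimethylcyclohexene ring is cut into two three-carbon pieces: C2 (the methyl-bearing alkene carbon), C1 and C6 (the gem-dimethyl carbon) on one side, the ring methylenes C3, C4 and C5 on the other. Because C2 and C6 both flank C1, the carbon that carries the side chain, a carbonyl at C1 makes both of them enolate carbons. The key step therefore merges an acyclic enone (after conjugate reduction) and 1-chloro-3-iodopropane into 2,2,6-trimethylcyclohexanone in one flask, forming the C6–C5 and C2–C3 bonds by two regiodefined enolate alkylations. The C1 carbonyl then becomes an enol triflate for attaching the chain; an anti-carbomagnesiation and a late ring-closing metathesis complete the target.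

Key step: step 1

Assumption: the facial preference of (R)-TRIP in the allenylboronate addition to enal 20 is taken to be the Re-face attack known for aryl and alkenyl aldehydes, which gives the (3R)-alcohol; the enantiomeric catalyst would be used if the preference were reversed.

Step 1
Reactants: 1 2-methylpent-1-en-3-one; 2 1-chloro-3-iodopropane
Product: 6 2,2,6-trimethylcyclohexan-1-one, via lithium enolate 3 (not isolated), via chloro ketone 4 (not isolated), via potassium enolate 5 (not isolated)
Conditions: Li(s-Bu)3BH (1.05 equiv), THF, −78 °C (slow addition of 1); 2 (1.05 equiv), DMPU, −78 → 23 °C; KOt-Bu (2.5 equiv, one equiv is bound by s-Bu3B), THF, 0 → 23 °C; NaOH, H2O2 work-up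
Reagents that add atoms: none
Why: Conjugate hydride delivery to the β-unsubstituted enone 1 should give only the tetrasubstituted lithium enolate 3, which is C-alkylated by the iodide end of 2 to create the quaternary C(CH3)2–CH2 bond; the resulting chloro ketone 4 can enolise only at its ethyl CH2, so KOt-Bu gives enolate 5, whose carbon displaces chloride to form the CH(CH3)–CH2 bond and the ring. The closest known reaction types are the reductive alkylation of enones through trialkylborohydride-generated enolates and the base-induced cyclisation of δ-halo ketones to cyclohexanones (a ketone α,α′-annulation with a 1,3-dihalide). The six-membered ring closes in the 6-(enolendo)-exo-tet mode, in which the enolate carbon can reach the backside of the C–Cl bond and C-alkylation is preferred over O-alkylation. The only new stereocentre, the methyl-bearing α-carbon of 6, is formed as a racemate and becomes sp2 in step 2, so no control element is needed. The step needs chemoselectivity between the two leaving groups (iodide reacts in the intermolecular stage, chloride survives for the ring closure) and regiocontrol of both enolates: the first is fixed by the position of the C=C bond in 1, the second by the quaternary carbon, which removes the alternative enolate and with it O-cyclisation to a dihydropyran.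

Step 2
Reactants: 6 2,2,6-trimethylcyclohexan-1-one
Product: 8 2,6,6-trimethylcyclohex-1-en-1-yl trifluoromethanesulfonate, via lithium enolate 7 (not isolated)
Conditions: LiN(i-Pr)2, THF, −78 → 0 °C; PhNTf2, −78 → 23 °C; H2O
Reagents that add atoms: N-phenylbis(trifluoromethanesulfonimide), O=S(=O)(N(c1ccccc1)S(=O)(=O)C(F)(F)F)C(F)(F)F
Why: The single remaining α-hydrogen of 6 is removed and the enolate is O-sulfonylated (enol triflate formation), which places the ring double bond between C1 and the methyl-bearing C2 without any regiochemical choice.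

Step 3
Reactants: 8 2,6,6-trimethylcyclohex-1-en-1-yl trifluoromethanesulfonate; 9 (4-bromobut-1-yn-1-yl)trimethylsilane
Product: 11 trimethyl[4-(2,6,6-trimethylcyclohex-1-en-1-yl)but-1-yn-1-yl]silane, via alkylzinc bromide 10 (not isolated)
Conditions: 9, Zn dust, LiCl, THF, 50 °C; then 8, Pd(OAc)2 (3 mol%), SPhos (6 mol%), THF/NMP, 60 °C
Reagents that add atoms: none
Why: Zinc insertion into the primary C–Br bond followed by Negishi coupling with the hindered alkenyl triflate should attach the side-chain carbon to C1, the bulky electron-rich phosphine favouring oxidative addition and reductive elimination over β-hydride elimination.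

Step 4
Reactants: 11 trimethyl[4-(2,6,6-trimethylcyclohex-1-en-1-yl)but-1-yn-1-yl]silane
Product: 12 2-(but-3-yn-1-yl)-1,3,3-trimethylcyclohex-1-ene
Conditions: K2CO3 (0.2 equiv), MeOH, 23 °C
Reagents that add atoms: none
Why: Base-catalysed methanolysis of the alkynyl C–Si bond (protodesilylation) frees the terminal alkyne for carbometalation and touches nothing else.

Step 5
Reactants: 12 2-(but-3-yn-1-yl)-1,3,3-trimethylcyclohex-1-ene; 13 oxirane
Product: 16 (3E)-4-methyl-6-(2,6,6-trimethylcyclohex-1-en-1-yl)hex-3-en-1-ol, via alkenylalane 14 (not isolated), via lithium alanate 15 (not isolated)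
Conditions: Me3Al, Cp2ZrCl2 (0.25 equiv), CH2Cl2, 0 → 23 °C; n-BuLi, THF, −78 °C; 13, −78 → 0 °C; H2O
Reagents that add atoms: trimethylaluminium, C[Al](C)C
Why: Zirconium-catalysed methylalumination (Negishi carboalumination) adds CH3 and Al syn across the terminal alkyne with CH3 on the internal carbon, which sets the (E)-trisubstituted alkene, and the derived alanate opens oxirane with retention of the alkene geometry.

Step 6
Reactants: 16 (3E)-4-methyl-6-(2,6,6-trimethylcyclohex-1-en-1-yl)hex-3-en-1-ol
Product: 17 2-[(3E)-6-bromo-3-methylhex-3-en-1-yl]-1,3,3-trimethylcyclohex-1-ene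
Conditions: CBr4, PPh3, CH2Cl2, 0 °C
Reagents that add atoms: tetrabromomethane, BrC(Br)(Br)Br
Why: Appel bromination converts the primary alcohol into the bromide under neutral conditions that should neither isomerise nor cyclise the polyene.

Step 7
Reactants: 18 2-methylidenepropane-1,3-diol
Product: 19 2-{[(tert-butyldiphenylsilyl)oxy]methyl}prop-2-en-1-ol
Conditions: 18 (3 equiv), TBDPSCl (1 equiv), imidazole, DMF, 0 °C
Reagents that add atoms: tert-butyl(chloro)diphenylsilane, CC(C)(C)[Si](Cl)(c1ccccc1)c1ccccc1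
Why: Statistical monosilylation of the symmetrical diol used in excess gives the mono-ether, the bulky silyl group being chosen because it resists O-to-O migration under the basic steps that follow.

Step 8
Reactants: 19 2-{[(tert-butyldiphenylsilyl)oxy]methyl}prop-2-en-1-ol
Product: 20 2-{[(tert-butyldiphenylsilyl)oxy]methyl}prop-2-enal
Conditions: MnO2, CH2Cl2, 23 °C (product used without storage)
Reagents that add atoms: none
Why: Manganese dioxide oxidises the allylic alcohol selectively to the enal (allylic oxidation) without over-oxidation or loss of the silyl ether.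

Step 9
Reactants: 20 2-{[(tert-butyldiphenylsilyl)oxy]methyl}prop-2-enal; 21 4,4,5,5-tetramethyl-2-(propa-1,2-dien-1-yl)-1,3,2-dioxaborolane
Product: 22 (3R)-2-{[(tert-butyldiphenylsilyl)oxy]methyl}hex-1-en-5-yn-3-ol
Conditions: 21 (1.5 equiv), (R)-TRIP phosphoric acid (5 mol%), 4 Å MS, toluene, 0 °C; H2O
Reagents that add atoms: none
Why: Chiral phosphoric acid-catalysed propargylation with the allenylboronate passes through a closed six-membered SE2′ transition state in which the catalyst binds the boronate and shields one aldehyde face, so that Re-face attack sets the (R)-carbinol centre under catalyst control.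

Step 10
Reactants: 22 (3R)-2-{[(tert-butyldiphenylsilyl)oxy]methyl}hex-1-en-5-yn-3-ol
Product: 24 (3R)-2-{[(tert-butyldiphenylsilyl)oxy]methyl}hept-1-en-5-yne-3,7-diol, via dilithio derivative 23 (not isolated)
Conditions: n-BuLi (2.2 equiv), THF, −78 → −20 °C; (CH2O)n, −78 → 23 °C; H2O
Reagents that add atoms: paraformaldehyde (formaldehyde equivalent), C=O
Why: Double deprotonation gives the alkoxide acetylide, whose carbon terminus adds to formaldehyde (acetylide hydroxymethylation) to install the propargylic alcohol that directs the next step, the carbinol centre being untouched.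

Step 11
Reactants: 17 2-[(3E)-6-bromo-3-methylhex-3-en-1-yl]-1,3,3-trimethylcyclohex-1-ene; 24 (3R)-2-{[(tert-butyldiphenylsilyl)oxy]methyl}hept-1-en-5-yne-3,7-diol
Product: 28 (2E,5R)-6-{[(tert-butyldiphenylsilyl)oxy]methyl}-2-[(3E)-4-methyl-6-(2,6,6-trimethylcyclohex-1-en-1-yl)hex-3-en-1-yl]hepta-2,6-diene-1,5-diol, via Grignard reagent 25 (not isolated), via bis(bromomagnesium) alkoxide 26 (not isolated), via alkenylmagnesium adduct 27 (not isolated)
Conditions: 17, Mg, THF, 40 °C; separately 24, MeMgBr (2.0 equiv), THF, 0 °C; combine (25 1.5 equiv), CuI (15 mol%), THF, 0 → 50 °C; H2O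
Reagents that add atoms: none
Why: In this copper-catalysed anti-carbomagnesiation of a 2-alkyn-1-ol the propargylic magnesium alkoxide directs the alkyl group to the alkyne carbon next to the CH2O group and magnesium to the distal carbon in a five-membered chelate, so the trans addition places the new chain cis to the CH2–CH(O) arm and protonation gives the required (2E) geometry.

Step 12
Reactants: 28 (2E,5R)-6-{[(tert-butyldiphenylsilyl)oxy]methyl}-2-[(3E)-4-methyl-6-(2,6,6-trimethylcyclohex-1-en-1-yl)hex-3-en-1-yl]hepta-2,6-diene-1,5-diol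
Product: 29 (3R,5E)-7-[(tert-butyldimethylsilyl)oxy]-2-{[(tert-butyldiphenylsilyl)oxy]methyl}-6-[(3E)-4-methyl-6-(2,6,6-trimethylcyclohex-1-en-1-yl)hex-3-en-1-yl]hepta-1,5-dien-3-ol
Conditions: TBSCl (1.05 equiv), imidazole, CH2Cl2, −20 → 0 °C
Reagents that add atoms: tert-butyl(chloro)dimethylsilane, CC(C)(C)[Si](C)(C)Cl
Why: Silylation discriminates the unhindered primary allylic hydroxyl from the hindered secondary one (selective silyl ether formation), leaving the latter free for acylation.

Step 13
Reactants: 29 (3R,5E)-7-[(tert-butyldimethylsilyl)oxy]-2-{[(tert-butyldiphenylsilyl)oxy]methyl}-6-[(3E)-4-methyl-6-(2,6,6-trimethylcyclohex-1-en-1-yl)hex-3-en-1-yl]hepta-1,5-dien-3-ol; 30 prop-2-enoyl chloride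
Product: 31 (3R,5E)-7-[(tert-butyldimethylsilyl)oxy]-2-{[(tert-butyldiphenylsilyl)oxy]methyl}-6-[(3E)-4-methyl-6-(2,6,6-trimethylcyclohex-1-en-1-yl)hex-3-en-1-yl]hepta-1,5-dien-3-yl prop-2-enoate
Conditions: 30, i-Pr2NEt, DMAP (cat.), CH2Cl2, −78 → 0 °C
Reagents that add atoms: none
Why: O-Acylation of the secondary alcohol installs the second alkene for ring closure with retention at the carbinol centre, since the C–O bond is not broken.

Step 14
Reactants: 31 (3R,5E)-7-[(tert-butyldimethylsilyl)oxy]-2-{[(tert-butyldiphenylsilyl)oxy]methyl}-6-[(3E)-4-methyl-6-(2,6,6-trimethylcyclohex-1-en-1-yl)hex-3-en-1-yl]hepta-1,5-dien-3-yl prop-2-enoate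
Product: 32 (5R)-4-{[(tert-butyldiphenylsilyl)oxy]methyl}-5-{(2E,6E)-3-{[(tert-butyldimethylsilyl)oxy]methyl}-7-methyl-9-(2,6,6-trimethylcyclohex-1-en-1-yl)nona-2,6-dien-1-yl}furan-2(5H)-one
Conditions: second-generation Grubbs catalyst (H2IMes)(PCy3)Cl2Ru=CHPh (10 mol%), CH2Cl2 (2 mM), 40 °C
Reagents that add atoms: none
Why: Ring-closing metathesis of the acrylate with the 1,1-disubstituted alkene forms the butenolide with loss of ethene, this closure delivering ruthenium to a terminal CH2 whereas closure onto the trisubstituted chain alkene would require bonding to its fully substituted carbon, and the neutral conditions preserve the C5 stereocentre.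

Step 15
Reactants: 32 (5R)-4-{[(tert-butyldiphenylsilyl)oxy]methyl}-5-{(2E,6E)-3-{[(tert-butyldimethylsilyl)oxy]methyl}-7-methyl-9-(2,6,6-trimethylcyclohex-1-en-1-yl)nona-2,6-dien-1-yl}furan-2(5H)-one
Product: 33 (6E)-neomanoalide
Conditions: HF·pyridine, pyridine, THF, 0 → 23 °C
Reagents that add atoms: none
Why: Fluoride cleavage of both silyl ethers (global desilylation) under weakly acidic conditions avoids the bases that could epimerise the γ-position of the butenolide.

Compound list

1 | 2-methylpent-1-en-3-one | C=C(C)C(=O)CC | starting material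
2 | 1-chloro-3-iodopropane | ClCCCI | starting material
3 | lithium 2-methylpent-2-en-3-olate | [Li+].CCC([O-])=C(C)C | intermediate (not isolated)
4 | 7-chloro-4,4-dimethylheptan-3-one | CCC(=O)C(C)(C)CCCCl | intermediate (not isolated)
5 | potassium 7-chloro-4,4-dimethylhept-2-en-3-olate | [K+].CC=C([O-])C(C)(C)CCCCl | intermediate (not isolated)
6 | 2,2,6-trimethylcyclohexan-1-one (racemic) | CC1CCCC(C)(C)C1=O | intermediate
7 | lithium 2,6,6-trimethylcyclohex-1-en-1-olate | [Li+].CC1=C([O-])C(C)(C)CCC1 | intermediate (not isolated)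
8 | 2,6,6-trimethylcyclohex-1-en-1-yl trifluoromethanesulfonate | CC1=C(OS(=O)(=O)C(F)(F)F)C(C)(C)CCC1 | intermediate
9 | (4-bromobut-1-yn-1-yl)trimethylsilane | C[Si](C)(C)C#CCCBr | starting material
10 | bromo[4-(trimethylsilyl)but-3-yn-1-yl]zinc | C[Si](C)(C)C#CCC[Zn]Br | intermediate (not isolated)
11 | trimethyl[4-(2,6,6-trimethylcyclohex-1-en-1-yl)but-1-yn-1-yl]silane | CC1=C(CCC#C[Si](C)(C)C)C(C)(C)CCC1 | intermediate
12 | 2-(but-3-yn-1-yl)-1,3,3-trimethylcyclohex-1-ene | CC1=C(CCC#C)C(C)(C)CCC1 | intermediate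
13 | oxirane | C1CO1 | starting material
14 | dimethyl[(1E)-2-methyl-4-(2,6,6-trimethylcyclohex-1-en-1-yl)but-1-en-1-yl]alumane | CC1=C(CC/C(C)=C/[Al](C)C)C(C)(C)CCC1 | intermediate (not isolated)
15 | lithium butyl(dimethyl)[(1E)-2-methyl-4-(2,6,6-trimethylcyclohex-1-en-1-yl)but-1-en-1-yl]aluminate | [Li+].CCCC[Al-](C)(C)/C=C(\C)CCC1=C(C)CCCC1(C)C | intermediate (not isolated)
16 | (3E)-4-methyl-6-(2,6,6-trimethylcyclohex-1-en-1-yl)hex-3-en-1-ol | CC1=C(CC/C(C)=C/CCO)C(C)(C)CCC1 | intermediate
17 | 2-[(3E)-6-bromo-3-methylhex-3-en-1-yl]-1,3,3-trimethylcyclohex-1-ene | CC1=C(CC/C(C)=C/CCBr)C(C)(C)CCC1 | intermediate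
18 | 2-methylidenepropane-1,3-diol | C=C(CO)CO | starting material
19 | 2-{[(tert-butyldiphenylsilyl)oxy]methyl}prop-2-en-1-ol | C=C(CO)CO[Si](c1ccccc1)(c1ccccc1)C(C)(C)C | intermediate
20 | 2-{[(tert-butyldiphenylsilyl)oxy]methyl}prop-2-enal | C=C(C=O)CO[Si](c1ccccc1)(c1ccccc1)C(C)(C)C | intermediate
21 | 4,4,5,5-tetramethyl-2-(propa-1,2-dien-1-yl)-1,3,2-dioxaborolane (allenylboronic acid pinacol ester) | C=C=CB1OC(C)(C)C(C)(C)O1 | starting material
22 | (3R)-2-{[(tert-butyldiphenylsilyl)oxy]methyl}hex-1-en-5-yn-3-ol | C#CC[C@@H](O)C(=C)CO[Si](c1ccccc1)(c1ccccc1)C(C)(C)C | intermediate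
23 | dilithio derivative of 22 (lithium alkoxide and lithium acetylide) | [Li+].[Li+].[C-]#CC[C@@H]([O-])C(=C)CO[Si](c1ccccc1)(c1ccccc1)C(C)(C)C | intermediate (not isolated)
24 | (3R)-2-{[(tert-butyldiphenylsilyl)oxy]methyl}hept-1-en-5-yne-3,7-diol | OCC#CC[C@@H](O)C(=C)CO[Si](c1ccccc1)(c1ccccc1)C(C)(C)C | intermediate
25 | bromo[(3E)-4-methyl-6-(2,6,6-trimethylcyclohex-1-en-1-yl)hex-3-en-1-yl]magnesium | CC1=C(CC/C(C)=C/CC[Mg]Br)C(C)(C)CCC1 | intermediate (not isolated)
26 | bis(bromomagnesium) dialkoxide of 24 | Br[Mg]OCC#CC[C@@H](O[Mg]Br)C(=C)CO[Si](c1ccccc1)(c1ccccc1)C(C)(C)C | intermediate (not isolated)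
27 | alkenylmagnesium adduct (28 as its bis(bromomagnesium) alkoxide with C–MgBr in place of the vinylic hydrogen, Mg cis to the CH2O group) | CC1=C(CC/C(C)=C/CC/C(CO[Mg]Br)=C(/[Mg]Br)C[C@@H](O[Mg]Br)C(=C)CO[Si](c2ccccc2)(c2ccccc2)C(C)(C)C)C(C)(C)CCC1 | intermediate (not isolated)
28 | (2E,5R)-6-{[(tert-butyldiphenylsilyl)oxy]methyl}-2-[(3E)-4-methyl-6-(2,6,6-trimethylcyclohex-1-en-1-yl)hex-3-en-1-yl]hepta-2,6-diene-1,5-diol | CC1=C(CC/C(C)=C/CC/C(CO)=C\C[C@@H](O)C(=C)CO[Si](c2ccccc2)(c2ccccc2)C(C)(C)C)C(C)(C)CCC1 | intermediate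
29 | (3R,5E)-7-[(tert-butyldimethylsilyl)oxy]-2-{[(tert-butyldiphenylsilyl)oxy]methyl}-6-[(3E)-4-methyl-6-(2,6,6-trimethylcyclohex-1-en-1-yl)hex-3-en-1-yl]hepta-1,5-dien-3-ol | CC1=C(CC/C(C)=C/CC/C(CO[Si](C)(C)C(C)(C)C)=C\C[C@@H](O)C(=C)CO[Si](c2ccccc2)(c2ccccc2)C(C)(C)C)C(C)(C)CCC1 | intermediate
30 | prop-2-enoyl chloride (acryloyl chloride) | C=CC(=O)Cl | starting material
31 | (3R,5E)-7-[(tert-butyldimethylsilyl)oxy]-2-{[(tert-butyldiphenylsilyl)oxy]methyl}-6-[(3E)-4-methyl-6-(2,6,6-trimethylcyclohex-1-en-1-yl)hex-3-en-1-yl]hepta-1,5-dien-3-yl prop-2-enoate | CC1=C(CC/C(C)=C/CC/C(CO[Si](C)(C)C(C)(C)C)=C\C[C@@H](OC(=O)C=C)C(=C)CO[Si](c2ccccc2)(c2ccccc2)C(C)(C)C)C(C)(C)CCC1 | intermediate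
32 | (5R)-4-{[(tert-butyldiphenylsilyl)oxy]methyl}-5-{(2E,6E)-3-{[(tert-butyldimethylsilyl)oxy]methyl}-7-methyl-9-(2,6,6-trimethylcyclohex-1-en-1-yl)nona-2,6-dien-1-yl}furan-2(5H)-one | CC1=C(CC/C(C)=C/CC/C(CO[Si](C)(C)C(C)(C)C)=C\C[C@H]2OC(=O)C=C2CO[Si](c3ccccc3)(c3ccccc3)C(C)(C)C)C(C)(C)CCC1 | intermediate
33 | (6E)-neomanoalide, (5R)-4-(hydroxymethyl)-5-{(2E,6E)-3-(hydroxymethyl)-7-methyl-9-(2,6,6-trimethylcyclohex-1-en-1-yl)nona-2,6-dien-1-yl}furan-2(5H)-one | CC1=C(CC/C(C)=C/CC/C(=C\C[C@H]2OC(=O)C=C2CO)CO)C(C)(C)CCC1 | target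

Total step count: 15 steps.
Longest linear sequence: 11 steps (steps 1–6, then 11–15); the second branch (steps 7–10) joins at step 11.

Steps most likely to fail

Step 1. The intermolecular C-alkylation of the hindered tetrasubstituted enolate may be slow in the presence of the borane. That would allow Michael addition of the enolate to unreduced enone, or O-alkylation, so the one-flask sequence would stall before ring closure. The fallback sets out from 2 and returns at 6; it makes the ring first and the quaternary carbon last. Purchased pentan-3-one is deprotonated with LiN(i-Pr)2 and alkylated with 2 to give 7-chloro-4-methylheptan-3-one F1. A second equivalent of LiN(i-Pr)2 removes a proton from the remaining CH2 (kinetic preference for CH2 over CH), and the enolate closes in the same 6-(enolendo)-exo-tet mode to 2,6-dimethylcyclohexan-1-one F2, forming the same two ring bonds. Methylation of F2 (LiN(i-Pr)2; MeI) then gives 6.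

Step 11. The copper-catalysed addition of a primary alkyl Grignard reagent to the internal alkynol bis-alkoxide may be too slow, so that protonation or homocoupling of the Grignard reagent takes over, or the second alkoxide may erode the regiocontrol. The fallback sets out from 24 and 17 and returns at 28. Ruthenium-catalysed trans-hydrostannation of 24 (Bu3SnH, [Cp*RuCl]4 cat., CH2Cl2), directed by the propargylic hydroxyl, should give (3R,5Z)-2-{[(tert-butyldiphenylsilyl)oxy]methyl}-6-(tributylstannyl)hepta-1,5-diene-3,7-diol F3. Iododestannylation (I2, CH2Cl2) gives the (5Z)-iodide F4 with retention. Zinc insertion into 17 (Zn, LiCl, THF) gives alkylzinc bromide F5. Negishi coupling of F5 with F4 (Pd(OAc)2, SPhos, slow addition, which tolerates free hydroxyl groups) delivers 28 with retention of the alkene geometry.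

Step 14. The ruthenium carbene may close onto the homoallylic trisubstituted alkene instead, giving a six-membered lactone with excision of the chain, or closure onto the 1,1-disubstituted alkene may be slow enough for the catalyst to decompose. The fallback sets out from 29 and returns at 32 without metathesis:
- Rhodium-catalysed hydroformylation (Rh(acac)(CO)2, PPh3, CO/H2, toluene, 70 °C) should engage only the terminal 1,1-disubstituted alkene of 29 and add the formyl group to its CH2 terminus. The aldehyde closes onto the neighbouring hydroxyl to give lactol F6.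
- Oxidation (PhI(OAc)2, TEMPO cat.) gives the saturated lactone F7.
- α-Selenenylation (LiN(i-Pr)2; PhSeBr, −78 °C) gives selenide F8.
- Oxidation (H2O2, pyridine, 0 °C) and syn-elimination of the selenoxide toward the only β-hydrogen gives butenolide 32.

Further compounds

F1 | step 1 | 7-chloro-4-methylheptan-3-one (racemic) | CCC(=O)C(C)CCCCl
F2 | step 1 | 2,6-dimethylcyclohexan-1-one (cis/trans mixture) | CC1CCCC(C)C1=O
F3 | step 11 | (3R,5Z)-2-{[(tert-butyldiphenylsilyl)oxy]methyl}-6-(tributylstannyl)hepta-1,5-diene-3,7-diol | OC/C([Sn](CCCC)(CCCC)CCCC)=C/C[C@@H](O)C(=C)CO[Si](c1ccccc1)(c1ccccc1)C(C)(C)C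
F4 | step 11 | (3R,5Z)-2-{[(tert-butyldiphenylsilyl)oxy]methyl}-6-iodohepta-1,5-diene-3,7-diol | OC/C(I)=C/C[C@@H](O)C(=C)CO[Si](c1ccccc1)(c1ccccc1)C(C)(C)C
F5 | step 11 | bromo[(3E)-4-methyl-6-(2,6,6-trimethylcyclohex-1-en-1-yl)hex-3-en-1-yl]zinc | CC1=C(CC/C(C)=C/CC[Zn]Br)C(C)(C)CCC1
F6 | step 14 | (5R)-4-{[(tert-butyldiphenylsilyl)oxy]methyl}-5-{(2E,6E)-3-{[(tert-butyldimethylsilyl)oxy]methyl}-7-methyl-9-(2,6,6-trimethylcyclohex-1-en-1-yl)nona-2,6-dien-1-yl}oxolan-2-ol (mixture at C2 and C4) | CC1=C(CC/C(C)=C/CC/C(CO[Si](C)(C)C(C)(C)C)=C\C[C@H]2OC(O)CC2CO[Si](c3ccccc3)(c3ccccc3)C(C)(C)C)C(C)(C)CCC1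
F7 | step 14 | (5R)-4-{[(tert-butyldiphenylsilyl)oxy]methyl}-5-{(2E,6E)-3-{[(tert-butyldimethylsilyl)oxy]methyl}-7-methyl-9-(2,6,6-trimethylcyclohex-1-en-1-yl)nona-2,6-dien-1-yl}oxolan-2-one (mixture at C4) | CC1=C(CC/C(C)=C/CC/C(CO[Si](C)(C)C(C)(C)C)=C\C[C@H]2OC(=O)CC2CO[Si](c3ccccc3)(c3ccccc3)C(C)(C)C)C(C)(C)CCC1
F8 | step 14 | 3-(phenylselanyl) derivative of lactone F7 (mixture at C3 and C4) | CC1=C(CC/C(C)=C/CC/C(CO[Si](C)(C)C(C)(C)C)=C\C[C@H]2OC(=O)C([Se]c3ccccc3)C2CO[Si](c3ccccc3)(c3ccccc3)C(C)(C)C)C(C)(C)CCC1
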